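**Assumption:** Artopetelin C as drawn has no stereocentre and no stereodefined alkene, so it is achiral; the route targets the exact constitution and needs no enantiocontrol.

## Retrosynthetic overview

1. Target 20 ⇐ tris-MOM ether 19 (global MOM removal).
2. 19 ⇐ dichlorovinyl ether 8 + bromochromane 18: one Pd operation makes the aryl–C2 bond (Negishi at the O-bearing C–Cl) and then closes the furan by C–H cyclisation at the only free ortho position.
3. 8 ⇐ resorcinol: Ir C–H borylation/oxidation adds the third oxygen as the only free OH; that OH carries the prenyl for the Claisen (reverse prenyl) and then the dichlorovinyl unit, so it must become the furan oxygen.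
4. 18 ⇐ 1,3-dibromobenzene: C2 prenylation/hydration (side chain), Ir C–H borylation/oxidation (7-OH), O-tert-allylation/Claisen on a symmetric phenol (6-prenyl), Pd C–O closure on the less hindered bromide (pyran ring).
5. Ring order: both benzene rings are purchased; pyran ring (step 13), then furan ring (step 14).

## Route

### Fragment A (benzofuran half)

**Step 1**
Reactants: 1 resorcinol
Product: 2 1,3-bis(methoxymethoxy)benzene
Conditions: MOMCl, i-Pr2NEt, CH2Cl2, 0 °C → rt
Reagents that add atoms: chloromethyl methyl ether, COCCl
Why: Standard phenol O-alkylation (MOM protection); MOM is stable to all later basic, organometallic and Pd steps.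

**Step 2**
Reactants: 2
Product: 3 3,5-bis(methoxymethoxy)phenol
Conditions: [Ir(OMe)(cod)]2 (1.5 mol%), dtbpy, B2pin2, THF, 80 °C; then aq. NaOH, H2O2, 0 °C (one pot)
Reagents that add atoms: hydrogen peroxide, OO
Why: Sterically controlled Ir-catalysed C–H borylation hits the only C–H not ortho to a substituent (C5), and boronate oxidation gives the phenol.

**Step 3**
Reactants: 3; 4 prenyl bromide
Product: 5 1,3-bis(methoxymethoxy)-5-[(3-methylbut-2-en-1-yl)oxy]benzene
Conditions: K2CO3, acetone, 50 °C
Reagents that add atoms: none beyond 4
Why: Williamson etherification of the single free phenol.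

**Step 4**
Reactants: 5
Product: 6 3,5-bis(methoxymethoxy)-2-(2-methylbut-3-en-2-yl)phenol
Conditions: PhNEt2, BSA, 150 °C; then K2CO3, MeOH, rt
Reagents that add atoms: none
Why: Aromatic Claisen [3,3] rearrangement of the prenyl ether gives the ortho 1,1-dimethylallyl phenol (the two ortho sites are equivalent), with amine solvent and in-situ silylation speeding rearomatisation to suppress para-Cope and abnormal-Claisen products.

**Step 5**
Reactants: 6; 7 trichloroethylene
Product: 8 1-{[(E)-1,2-dichloroethenyl]oxy}-3,5-bis(methoxymethoxy)-2-(2-methylbut-3-en-2-yl)benzene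
Conditions: K2CO3, DMF, 65 °C
Reagents that add atoms: none beyond 7
Why: Base generates dichloroacetylene from trichloroethylene and the phenoxide adds anti across it, giving the (E)-1,2-dichlorovinyl ether (known phenol to dichlorovinyl ether reaction).

### Fragment B (chroman half)

**Step 6**
Reactants: 9 1,3-dibromobenzene; 4 prenyl bromide
Product: 10 1,3-dibromo-2-(3-methylbut-2-en-1-yl)benzene
Conditions: LDA, THF, −78 °C; CuBr·SMe2; then 4, −78 → −20 °C
Reagents that add atoms: none beyond 4
Why: Deprotonation occurs at the most acidic C–H between the two bromines, and the arylcopper is alkylated by SN2 at the primary terminus to give the linear prenyl arene.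

**Step 7**
Reactants: 10
Product: 11 4-(2,6-dibromophenyl)-2-methylbutan-2-ol
Conditions: Co(acac)2 (cat.), PhSiH3, O2 (1 atm), i-PrOH, rt
Reagents that add atoms: dioxygen, O=O
Why: Mukaiyama hydration (metal-hydride H-atom transfer) gives the Markovnikov tertiary alcohol and leaves the aryl bromides untouched.

**Step 8**
Reactants: 11
Product: 12 3,5-dibromo-4-(3-hydroxy-3-methylbutyl)phenol
Conditions: [Ir(OMe)(cod)]2, dtbpy, B2pin2 (1.5 equiv), THF, 80 °C; then aq. NaOH, H2O2, 0 °C
Reagents that add atoms: hydrogen peroxide, OO
Why: Ir-catalysed C–H borylation of a 1,2,3-trisubstituted arene occurs only at the C–H flanked by two hydrogens (para to the chain), and oxidation gives a symmetric phenol.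

**Step 9**
Reactants: 13 2-methylbut-3-en-2-ol
Product: 14 methyl 2-methylbut-3-en-2-yl carbonate
Conditions: n-BuLi, THF, −78 °C; ClCO2Me, → rt
Reagents that add atoms: methyl chloroformate, COC(=O)Cl
Why: Simple alkoxide acylation to the allylic carbonate.

**Step 10**
Reactants: 12; 14
Product: 15 4-{2,6-dibromo-4-[(2-methylbut-3-en-2-yl)oxy]phenyl}-2-methylbutan-2-ol
Conditions: Pd(PPh3)4 (3 mol%), THF, 0 °C → rt
Reagents that add atoms: none beyond 14
Why: Tsuji–Trost O-allylation in which the phenoxide attacks the more substituted terminus of the 1,1-dimethyl-π-allyl palladium (kinetic branched ether); the tertiary alcohol and aryl bromides do not react at this temperature.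

**Step 11**
Reactants: 15
Product: 16 3,5-dibromo-4-(3-hydroxy-3-methylbutyl)-2-(3-methylbut-2-en-1-yl)phenol
Conditions: toluene, 115 °C (sealed)
Reagents that add atoms: none
Why: Aromatic Claisen [3,3] rearrangement of the tert-allyl ether gives the ortho prenyl phenol as a single regioisomer, because the two ortho sites are equivalent and the para site is blocked.

**Step 12**
Reactants: 16
Product: 17 4-[2,6-dibromo-4-(methoxymethoxy)-3-(3-methylbut-2-en-1-yl)phenyl]-2-methylbutan-2-ol
Conditions: MOMCl (1.2 equiv), i-Pr2NEt, CH2Cl2, 0 °C → rt
Reagents that add atoms: chloromethyl methyl ether, COCCl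
Why: Chemoselective protection of the phenol; the hindered tertiary alcohol is inert under these conditions.

**Step 13**
Reactants: 17
Product: 18 5-bromo-7-(methoxymethoxy)-2,2-dimethyl-6-(3-methylbut-2-en-1-yl)chromane
Conditions: Pd(OAc)2 (3 mol%), t-BuXPhos, Cs2CO3, toluene, 70 °C
Reagents that add atoms: none
Why: Buchwald-type intramolecular Pd C–O coupling of the tertiary alkoxide, where oxidative addition is expected at the bromide with one ortho substituent and not the one flanked by two alkyl groups, so the pyran closes para to the prenyl group and the hindered bromide is kept.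

### Union and end game

**Step 14**
Reactants: 18 (1.0 equiv); 8 (1.1 equiv)
Product: 19 5-[4,6-bis(methoxymethoxy)-7-(2-methylbut-3-en-2-yl)-1-benzofuran-2-yl]-7-(methoxymethoxy)-2,2-dimethyl-6-(3-methylbut-2-en-1-yl)chromane
Conditions: 18, t-BuLi, THF, −78 °C; ZnCl2, → rt; then 8, XPhos Pd G3 (4 mol%), THF, 50 °C; then K2CO3, KOPiv, DMA, 110 °C (one pot)
Reagents that add atoms: none
Why: Proposed new method: one-pot Negishi arylation / intramolecular C–H alkenylation of an aryl (E)-1,2-dichlorovinyl ether with a 2,6-dialkylarylzinc; Pd inserts first into the more electrophilic C–Cl geminal to oxygen and couples with the arylzinc with retention to give the (Z)-1-aryl-2-chlorovinyl ether, then inserts into the remaining C–Cl (cis to OAr) and a pivalate-assisted concerted metalation–deprotonation at the only free ortho C–H (the ortho tert-alkyl group turns the vinyl unit toward it) followed by reductive elimination closes the furan; the closest known reaction is the sequential Suzuki coupling/direct arylation of (E)-1,2-dichlorovinyl aryl ethers with unhindered arylboronic acids to 2-arylbenzofurans, not shown with organozincs, di-ortho-substituted nucleophiles or a pentasubstituted tri-oxygenated ring.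

**Step 15**
Reactants: 19
Product: 20 Artopetelin C
Conditions: TMSOTf, 2,2′-bipyridyl, MeCN, 0 °C → rt; then H2O
Reagents that add atoms: none
Why: Buffered silyl-triflate cleavage of aryl MOM ethers (via aryl TMS ethers, hydrolysed on work-up) avoids free protic acid, so the o-prenylphenol, the reverse-prenyl group and the benzofuran should survive without chroman formation or allyl migration.

## Compound list

1 | resorcinol | Oc1cccc(O)c1 | starting material
2 | 1,3-bis(methoxymethoxy)benzene | COCOc1cccc(OCOC)c1 | intermediate
3 | 3,5-bis(methoxymethoxy)phenol | COCOc1cc(O)cc(OCOC)c1 | intermediate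
4 | prenyl bromide (1-bromo-3-methylbut-2-ene) | CC(C)=CCBr | starting material
5 | 1,3-bis(methoxymethoxy)-5-[(3-methylbut-2-en-1-yl)oxy]benzene | COCOc1cc(OCC=C(C)C)cc(OCOC)c1 | intermediate
6 | 3,5-bis(methoxymethoxy)-2-(2-methylbut-3-en-2-yl)phenol | C=CC(C)(C)c1c(O)cc(OCOC)cc1OCOC | intermediate
7 | trichloroethylene | ClC=C(Cl)Cl | starting material
8 | 1-{[(E)-1,2-dichloroethenyl]oxy}-3,5-bis(methoxymethoxy)-2-(2-methylbut-3-en-2-yl)benzene | Cl/C=C(/Cl)Oc1cc(OCOC)cc(OCOC)c1C(C)(C)C=C | intermediate
9 | 1,3-dibromobenzene | Brc1cccc(Br)c1 | starting material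
10 | 1,3-dibromo-2-(3-methylbut-2-en-1-yl)benzene | CC(C)=CCc1c(Br)cccc1Br | intermediate
11 | 4-(2,6-dibromophenyl)-2-methylbutan-2-ol | CC(C)(O)CCc1c(Br)cccc1Br | intermediate
12 | 3,5-dibromo-4-(3-hydroxy-3-methylbutyl)phenol | CC(C)(O)CCc1c(Br)cc(O)cc1Br | intermediate
13 | 2-methylbut-3-en-2-ol | CC(C)(O)C=C | starting material
14 | methyl 2-methylbut-3-en-2-yl carbonate | COC(=O)OC(C)(C)C=C | intermediate
15 | 4-{2,6-dibromo-4-[(2-methylbut-3-en-2-yl)oxy]phenyl}-2-methylbutan-2-ol | CC(C)(O)CCc1c(Br)cc(OC(C)(C)C=C)cc1Br | intermediate
16 | 3,5-dibromo-4-(3-hydroxy-3-methylbutyl)-2-(3-methylbut-2-en-1-yl)phenol | CC(C)=CCc1c(O)cc(Br)c(CCC(C)(C)O)c1Br | intermediate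
17 | 4-[2,6-dibromo-4-(methoxymethoxy)-3-(3-methylbut-2-en-1-yl)phenyl]-2-methylbutan-2-ol | CC(C)=CCc1c(OCOC)cc(Br)c(CCC(C)(C)O)c1Br | intermediate
18 | 5-bromo-7-(methoxymethoxy)-2,2-dimethyl-6-(3-methylbut-2-en-1-yl)chromane | COCOc1cc2OC(C)(C)CCc2c(Br)c1CC=C(C)C | intermediate
19 | 5-[4,6-bis(methoxymethoxy)-7-(2-methylbut-3-en-2-yl)-1-benzofuran-2-yl]-7-(methoxymethoxy)-2,2-dimethyl-6-(3-methylbut-2-en-1-yl)chromane | C=CC(C)(C)c1c(OCOC)cc(OCOC)c2cc(-c3c(CC=C(C)C)c(OCOC)cc4c3CCC(C)(C)O4)oc12 | intermediate
20 | Artopetelin C | C=CC(C)(C)c1c(O)cc(O)c2cc(-c3c(CC=C(C)C)c(O)cc4c3CCC(C)(C)O4)oc12 | target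

## Summary

**Total steps:** 15.
**Longest linear sequence:** 9 (steps 6, 7, 8, 10, 11, 12, 13, 14, 15), which is 60% of the total. The resorcinol branch is 7 steps to the target.

**Three steps most likely to fail, with fallbacks**

1. **Step 14 (proposed new cascade).** The hindered arylzinc may couple poorly at the dichlorovinyl carbon, or the C–H closure may stall in the presence of zinc salts. Fallback (known chemistry, different approach): convert phenol 6 by Mg-mediated ortho-formylation (MgCl2, Et3N, paraformaldehyde), Ramirez gem-dibromo-olefination and Cu-catalysed intramolecular C–O coupling into the 2-bromobenzofuran, then join it to the arylzinc from 18 by an ordinary Negishi coupling.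

2. **Step 4 (Claisen to the reverse-prenyl phenol).** The free para position may allow para-Cope or abnormal-Claisen products. Fallback: block the para position first.
   - Lithiate 2 between the two OMOM groups and brominate.
   - Carry out Ir borylation/oxidation, O-prenylation and Claisen; ortho sites are equivalent and the para site is now blocked.
   - Remove the bromine by Br–Li exchange and protonation to reach 6.

3. **Step 13 (site-selective C–O closure).** Oxidative addition may not discriminate cleanly between the two bromides. Fallback: cyclise the symmetric dibromide 11 directly to 5-bromo-2,2-dimethylchromane, where no selectivity is needed. Then install the 7-OH by Ir borylation/oxidation and the 6-prenyl by O-tert-allylation/Claisen (C6 favoured electronically; the C8 isomer is separated), and protect as MOM to reach 18.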